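The lactone ring (O1, C2, C3, C4, C5) is disconnected at C4–C5 and O1–C2. C5 is an isolated OCH2 unit whose only carbon neighbour, C4, lies α to the aroyl ketone and β to the lactone carbonyl C2, so C5 maps onto formaldehyde and the ring onto a hydroxymethylation–lactonisation. In one telescoped operation the ketone silyl enol ether adds to formaldehyde, the new primary alcohol closes the ring on the methyl ester, and C4 is equilibrated to trans under the control of C3. The precursor is an acyclic, bis-O-benzylated methyl (R)-2-benzyl-4-aryl-4-oxobutanoate whose single stereocentre comes from asymmetric hydrogenation of a Stobbe half-ester; debenzylation finishes the synthesis.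

Key step: step 5

Remark on numbering and configuration: lactone numbering (O1, C2 = lactone C=O, C3 = benzyl-bearing, C4 = aroyl-bearing, C5 = OCH2) is used for the corresponding atoms of the open-chain compounds as well. The target is the (3R,4R) lactone, which is the trans isomer (C3 benzyl and C4 aroyl on opposite ring faces). C3 keeps the descriptor R from compound 4 onward because the CIP ranking of its substituents never changes.

Assumption: the (S,S) antipode of Et-DuPhos is taken to deliver the R acid in step 2, by analogy with itaconate half-esters. The sense is to be checked on the first batch (chiral HPLC, sign of rotation) and the (R,R) ligand used instead if required.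

Step 1
Reactants: 1 4-benzyloxy-3-methoxybenzaldehyde (O-benzylvanillin); 2 dimethyl succinate
Product: 3 (E)-4-(4-benzyloxy-3-methoxyphenyl)-3-(methoxycarbonyl)but-3-enoic acid (Stobbe half-ester, aryl trans to CO2Me)
Conditions: NaOMe, MeOH, reflux; then aq. HCl
Reagents that add atoms: none
Why: Stobbe condensation, in which the succinate enolate adds to the non-enolisable aldehyde, the alkoxide lactonises onto the distal ester and E1cB opening of that lactone leaves the conjugated methyl ester and a free CH2CO2H arm, the E-alkene being expected to predominate and to be purified by crystallisation, while the aryl benzyl and methyl ethers are inert to methoxide.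

Step 2
Reactants: 3 (E)-4-(4-benzyloxy-3-methoxyphenyl)-3-(methoxycarbonyl)but-3-enoic acid
Product: 4 (R)-4-(4-benzyloxy-3-methoxyphenyl)-3-(methoxycarbonyl)butanoic acid [(R)-2-(4-benzyloxy-3-methoxybenzyl)succinic acid 1-methyl ester]
Conditions: [Rh(cod)((S,S)-Et-DuPhos)]BF4 (1 mol%), NaOMe (10 mol%), H2 (5 bar), MeOH, rt
Reagents that add atoms: none
Why: Rh-bisphosphine asymmetric hydrogenation of an itaconate-type half-ester, in which the carboxylate arm and the alkene chelate rhodium so that the C2-symmetric ligand dictates the face of H2 delivery and sets the future lactone C3 as R, while the homogeneous Rh catalyst leaves the benzyl ether untouched.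

Step 3
Reactants: 5 4-bromo-2-methoxyphenol
Product: 6 1-(benzyloxy)-4-bromo-2-methoxybenzene
Conditions: BnBr, K2CO3, DMF, rt
Reagents that add atoms: benzyl bromide, BrCc1ccccc1
Why: Williamson ether synthesis, in which the phenoxide is the only nucleophile present and SN2 displacement on benzyl bromide should be clean.

Step 4
Reactants: 4 (R)-4-(4-benzyloxy-3-methoxyphenyl)-3-(methoxycarbonyl)butanoic acid; 6 1-(benzyloxy)-4-bromo-2-methoxybenzene
Product: 10 methyl (R)-2-(4-benzyloxy-3-methoxybenzyl)-4-(4-benzyloxy-3-methoxyphenyl)-4-oxobutanoate, via acid chloride 7 (not isolated), via arylmagnesium bromide 8 (not isolated), via arylzinc chloride 9 (not isolated)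
Conditions: 4: (COCl)2, DMF (cat.), CH2Cl2, 0 °C → rt, evaporate; 6: Mg, THF, 40 °C, then ZnCl2, 0 °C; then both, Pd(PPh3)4 (5 mol%), THF, 0 °C → rt
Reagents that add atoms: none
Why: Negishi acylation, in which Pd(0) inserts into the acyl C–Cl bond, the aryl group is transferred from zinc and reductive elimination gives the aryl ketone, while the arylzinc chloride is too mild to add to the methyl ester or the new ketone and the base-free medium leaves C3 (α to the ester only) untouched.

Step 5
Reactants: 10 methyl (R)-2-(4-benzyloxy-3-methoxybenzyl)-4-(4-benzyloxy-3-methoxyphenyl)-4-oxobutanoate; 11 formaldehyde (37% aqueous solution)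
Product: 15 (3R,4R)-3-(4-benzyloxy-3-methoxybenzyl)-4-(4-benzyloxy-3-methoxybenzoyl)dihydrofuran-2(3H)-one (trans), via silyl enol ether 12 (not isolated), via hydroxymethyl keto ester 13 (not isolated), via cis lactone 14 (not isolated)
Conditions: TMSOTf, Et3N, CH2Cl2, 0 °C; then aq. HCHO, Yb(OTf)3 (10 mol%), THF, rt; then TsOH·H2O (cat.), CH2Cl2, rt; then DBU (0.2 equiv), rt (crude material carried from stage to stage after extractive work-up)
Reagents that add atoms: none
Why: TMSOTf/Et3N silylates only the aryl ketone, because its α-CH2 (C4) enolises far more readily than the tertiary ester α-CH (C3), and the silyl enol ether 12 then adds to Yb(III)-activated formaldehyde in a Mukaiyama aldol that forms C4–C5 and gives the γ-hydroxy ester 13. The closest known reaction type is the lanthanide-triflate-catalysed hydroxymethylation of ketone silyl enol ethers with aqueous formaldehyde, followed by acid-catalysed lactonisation of a γ-hydroxy ester as used for β-aroyl-γ-butyrolactones. The ring closes by 5-exo-trig acyl substitution of the C5 hydroxyl on the ester carbonyl C2 (O1–C2 bond, methanol lost), which also takes the β-hydroxy ketone out of retro-aldol and dehydration pathways. The new stereocentre C4 is set after bond formation, under thermodynamic control: catalytic DBU enolises C4 (α to the ketone) so that cis lactone 14 drains into trans lactone 15, the fixed (R)-C3 benzyl group being the controlling element. The selectivities needed are mono-hydroxymethylation at C4 alone, secured by one preformed nucleophile equivalent whose aldol product cannot enolise in the Lewis-acidic medium and by washing out formaldehyde before base is added, and retention of C3, whose proton is activated only by the ester or lactone carbonyl and is much less acidic than C4–H. Ring opening by E1cB loss of the O1 carboxylate from the C4 enolate is the reverse of a 5-endo-trig closure and would use up base stoichiometrically, so a catalytic amount of amidine should keep it marginal.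

Step 6
Reactants: 15 (3R,4R)-3-(4-benzyloxy-3-methoxybenzyl)-4-(4-benzyloxy-3-methoxybenzoyl)dihydrofuran-2(3H)-one
Product: 16 (3R,4R)-4-(4-hydroxy-3-methoxybenzoyl)-3-(4-hydroxy-3-methoxybenzyl)dihydrofuran-2(3H)-one (target)
Conditions: H2 (1 atm), 10% Pd/C, EtOAc, rt, stopped once both benzyl groups are gone
Reagents that add atoms: none
Why: Heterogeneous Pd-catalysed hydrogenolysis should cleave the two benzylic C–O bonds of the aryl benzyl ethers quickly, whereas the aryl ketone (deactivated by its para oxygen donor) and the non-benzylic lactone C5–O1 bond react far more slowly in neutral EtOAc at 1 atm, and neither acid nor base is present to disturb C3 or C4.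

Compound list
1 | 4-benzyloxy-3-methoxybenzaldehyde (O-benzylvanillin) | COc1cc(C=O)ccc1OCc1ccccc1 | starting material
2 | dimethyl succinate | COC(=O)CCC(=O)OC | starting material
3 | (E)-4-(4-benzyloxy-3-methoxyphenyl)-3-(methoxycarbonyl)but-3-enoic acid | COc1cc(/C=C(\CC(=O)O)C(=O)OC)ccc1OCc1ccccc1 | intermediate
4 | (R)-4-(4-benzyloxy-3-methoxyphenyl)-3-(methoxycarbonyl)butanoic acid | COc1cc(C[C@H](CC(=O)O)C(=O)OC)ccc1OCc1ccccc1 | intermediate
5 | 4-bromo-2-methoxyphenol | COc1cc(Br)ccc1O | starting material
6 | 1-(benzyloxy)-4-bromo-2-methoxybenzene | COc1cc(Br)ccc1OCc1ccccc1 | intermediate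
7 | methyl (R)-2-(4-benzyloxy-3-methoxybenzyl)-4-chloro-4-oxobutanoate (acid chloride) | COc1cc(C[C@H](CC(=O)Cl)C(=O)OC)ccc1OCc1ccccc1 | intermediate
8 | (4-benzyloxy-3-methoxyphenyl)magnesium bromide | COc1cc([Mg]Br)ccc1OCc1ccccc1 | intermediate
9 | (4-benzyloxy-3-methoxyphenyl)zinc chloride | COc1cc([Zn]Cl)ccc1OCc1ccccc1 | intermediate
10 | methyl (R)-2-(4-benzyloxy-3-methoxybenzyl)-4-(4-benzyloxy-3-methoxyphenyl)-4-oxobutanoate | COc1cc(C[C@H](CC(=O)c2ccc(OCc3ccccc3)c(OC)c2)C(=O)OC)ccc1OCc1ccccc1 | intermediate
11 | formaldehyde | C=O | starting material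
12 | methyl (2R,3Z)-2-(4-benzyloxy-3-methoxybenzyl)-4-(4-benzyloxy-3-methoxyphenyl)-4-(trimethylsilyloxy)but-3-enoate (silyl enol ether) | COc1cc(C[C@H](/C=C(\O[Si](C)(C)C)c2ccc(OCc3ccccc3)c(OC)c2)C(=O)OC)ccc1OCc1ccccc1 | intermediate
13 | methyl (2R)-2-(4-benzyloxy-3-methoxybenzyl)-4-(4-benzyloxy-3-methoxyphenyl)-3-(hydroxymethyl)-4-oxobutanoate, both C3 epimers (hydroxymethyl keto ester) | COc1cc(C[C@H](C(CO)C(=O)c2ccc(OCc3ccccc3)c(OC)c2)C(=O)OC)ccc1OCc1ccccc1 | intermediate
14 | (3R,4S)-3-(4-benzyloxy-3-methoxybenzyl)-4-(4-benzyloxy-3-methoxybenzoyl)dihydrofuran-2(3H)-one (cis lactone) | COc1cc(C[C@H]2C(=O)OC[C@H]2C(=O)c2ccc(OCc3ccccc3)c(OC)c2)ccc1OCc1ccccc1 | intermediate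
15 | (3R,4R)-3-(4-benzyloxy-3-methoxybenzyl)-4-(4-benzyloxy-3-methoxybenzoyl)dihydrofuran-2(3H)-one (trans lactone) | COc1cc(C[C@H]2C(=O)OC[C@@H]2C(=O)c2ccc(OCc3ccccc3)c(OC)c2)ccc1OCc1ccccc1 | intermediate
16 | (3R,4R)-4-(4-hydroxy-3-methoxybenzoyl)-3-(4-hydroxy-3-methoxybenzyl)dihydrofuran-2(3H)-one | COc1cc(C[C@H]2C(=O)OC[C@@H]2C(=O)c2ccc(O)c(OC)c2)ccc1O | target

Total step count: 6. Longest linear sequence: 5 steps (1 → 2 → 4 → 5 → 6); step 3 is a one-step side branch.

Steps most likely to fail

Step 5. Two processes are the main risks. Protodesilylation of the enol ether in the aqueous Lewis-acid medium may outrun addition to formaldehyde, which would merely return 10. During the base stage, C4 equilibration may be incomplete or accompanied by β-elimination of the lactone carboxylate. The fallback sets out from 10 and comes back at 15. The methyl ester is saponified (LiOH, THF–H2O, 0 °C) to (R)-2-(4-benzyloxy-3-methoxybenzyl)-4-(4-benzyloxy-3-methoxyphenyl)-4-oxobutanoic acid F1. Its sodium salt is treated with about one equivalent of formalin in dilute aqueous NaOH at room temperature, the classical crossed aldol of β-aroylpropionates, in which the carboxylate shields C3 from deprotonation. This should give (2R)-2-(4-benzyloxy-3-methoxybenzyl)-4-(4-benzyloxy-3-methoxyphenyl)-3-(hydroxymethyl)-4-oxobutanoic acid F2 as both C3 epimers. Acidification and gentle warming should lactonise it to the 14/15 mixture, which the same catalytic DBU treatment should converge on 15.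

Step 4. Intramolecular Friedel–Crafts acylation of the electron-rich benzyl ring by the acid chloride (helped by zinc and magnesium halides), or ketene formation, may compete with Pd-catalysed acyl transfer. The fallback sets out from 4 and comes back at 10. The acid is converted (EtSH, EDC·HCl, DMAP, CH2Cl2) into the thioester methyl (R)-2-(4-benzyloxy-3-methoxybenzyl)-4-(ethylsulfanyl)-4-oxobutanoate F3, an acyl donor too mild for either side reaction. Fukuyama coupling of it with arylzinc chloride 9 (PdCl2(PPh3)2, THF–toluene, rt) should then give 10.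

Step 6. Over-reduction may occur: hydrogenation of the aryl ketone to the benzylic alcohol and hydrogenolysis beyond it, competing with O-debenzylation. The fallback sets out from 15 and ends at 16. It is a non-reductive debenzylation with BCl3 and pentamethylbenzene as benzyl-cation scavenger (CH2Cl2, −78 °C), which should spare the ketone, the lactone and the methyl ethers. This fallback makes no new compound (F0).

Further compounds
F1 | step 5 | (R)-2-(4-benzyloxy-3-methoxybenzyl)-4-(4-benzyloxy-3-methoxyphenyl)-4-oxobutanoic acid | COc1cc(C[C@H](CC(=O)c2ccc(OCc3ccccc3)c(OC)c2)C(=O)O)ccc1OCc1ccccc1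
F2 | step 5 | (2R)-2-(4-benzyloxy-3-methoxybenzyl)-4-(4-benzyloxy-3-methoxyphenyl)-3-(hydroxymethyl)-4-oxobutanoic acid, both C3 epimers | COc1cc(C[C@H](C(CO)C(=O)c2ccc(OCc3ccccc3)c(OC)c2)C(=O)O)ccc1OCc1ccccc1
F3 | step 4 | methyl (R)-2-(4-benzyloxy-3-methoxybenzyl)-4-(ethylsulfanyl)-4-oxobutanoate | COc1cc(C[C@H](CC(=O)SCC)C(=O)OC)ccc1OCc1ccccc1
F0 | step 6 | none | none
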